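A spare 0.00600 M of reagent is what the amber run holds beyond its left-handed substrate, since equivalents count on the left-handed substrate and not on both substrates. I call this difference the margin. Left-handed product reaches 47.2 % at 2.50 h, so I treat the right-handed substrate as a bystander for now.

| flask | left-handed substrate | right-handed substrate | reagent | free catalyst | remark | time |
|---|---|---|---|---|---|---|
| amber | 0.030 M | 0.030 M | 1.2 equiv | 2.5 mol% | run made earlier |  |
| east | 0.020 M | 0.020 M | 1.20 equiv | 2.5 mol% |  | 4.0 h |
| south-west | 0.020 M | 0.020 M | 1.50 equiv | 2.5 mol% |  | 4.0 h |
| west | 0.020 M | 0.020 M | 2.50 equiv | 2.5 mol% |  | 4.0 h |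

amber run (percent of the left-handed substrate and right-handed substrate together charged)

| time / h | left-handed product / % |
|---|---|
| 0.200 | 14.3 |
| 0.667 | 32.9 |
| 1.00 | 39.0 |
| 1.50 | 44.1 |
| 2.50 | 47.2 |

(each reading ± 0.5 percentage points)

- amount of left-handed product at the end, in percent of the left-handed substrate and right-handed substrate together charged for east, south-west, west, in this order
- the shape of the row from first to last (falls, then rises / hardly changes / rises, then falls / falls all the way / rises all the way)

- free catalyst is single-handed; left-handed substrate and right-handed substrate are mirror images of each other, charged as a racemate, each of them at the stated concentration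
- the numbers in the tables scatter with a standard deviation of 0.5 percentage points
- "hardly changes" means that all values lie within two and a half points (for a concentration: within two and a half percent of the largest)
- no earlier run changes the charge of free catalyst; that part of a forecast is a guess

Suppose the rate is k[left-handed substrate][reagent]. Then [reagent] − [left-handed substrate] stays at the margin, and the integrated law gives k from each reading. My objection comes at once: the first reading gives 0.0150 M⁻¹ s⁻¹, but the fourth gives 0.0250 M⁻¹ s⁻¹, so k is not constant. I suspect the catalyst is held up while substrate is plentiful. The question concerns the tail, however, and the last reading gives 0.0248 M⁻¹ s⁻¹, which matches the fourth, so I keep the late value.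

A second objection is that the same mol% on 0.020 M means less catalyst, by a factor of 0.667. If the rate follows the catalyst, k becomes 0.0166 M⁻¹ s⁻¹.

Once [left-handed substrate] falls below the margin, [reagent] stays near the margin and the left-handed substrate decays in a pseudo-first-order way. The margin time is one over k times the margin: 4.17 h for east, about the run time. For south-west it is 1.67 h, and for west 0.556 h, well inside the run. This is the crossing: east stops in its tail, and west finishes. The integrated law gives me 45.3 %, 48.4 % and 50.0 %, a row that rises throughout. A last objection stays open: the amber readings are of product and say nothing directly about the catalyst, they end at 2.50 h while these flasks run to 4.0 h, and my reckoning allows for no loss of catalyst.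

The forecast gave 48.5 %, 49.5 % and 50 %, shape hardly changes, reasoning that "The row therefore sits at the ceiling". The flasks give 44.9 %, 48.6 % and 50.0 %: rises all the way.

    reagent + catalyst intermediate A → free catalyst + left-handed product (k = 0.670 M⁻¹ s⁻¹)
    reagent + catalyst intermediate B → free catalyst + right-handed product (k = 0.220 M⁻¹ s⁻¹)
    free catalyst + right-handed substrate ⇌ catalyst intermediate B (K = 25.0 M⁻¹, k = 6.10 M⁻¹ s⁻¹)
    free catalyst → spent catalyst (k = 2.00 × 10⁻⁴ s⁻¹)
    free catalyst + left-handed substrate ⇌ catalyst intermediate A (K = 240 M⁻¹, k = 160 M⁻¹ s⁻¹)

In east, the margin time of 4.17 h is longer than the 0.96 h half-life of free catalyst by its own decay, and at 4.00 h spent catalyst stands at 67.4 % of the catalyst charged, with 9.9 % of the charged left-handed substrate still unbound. In west, the margin time of 0.556 h is shorter than the 0.963 h that the same decay gives, and at 4.00 h, with spent catalyst at 83.8 %, the unbound left-handed substrate is down to 0.012 % of its charge.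

The runs come from a simulation with made-up constants; noise was put on by code.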